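I had to say what share of the amber charge would stand as target at 48 min, and what order the starting material shows near the red charge. Both depend on how conversion moves with charge.

all flasks: free catalyst 10.0 mM

|  | starting material | time |
|---|---|---|
| red | 200 mM |  |
| ochre | 300 mM |  |
| amber | 600 mM | 48 min |

- red run (time / min: [target] / mM): 6.0: 41.5; 12: 70.0; 18: 89.0; 24: 99.8; 30: 111.7; 36: 117.7; 42: 127.0; 48: 131.1
- ochre run (time / min: [target] / mM): 6.0: 67.4; 12: 109.1; 18: 137.4; 24: 157.3; 30: 172.5; 36: 184.1; 42: 192.9; 48: 202.7

(readings scatter by 1 mM)

- the exponent of [starting material] in the starting rate at the charge of the red run (at the point where two percent of the starting material have become target) (one fixed amount of target, the same in the runs compared)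
- target in the amber run at 48 min, as a share of the starting material charged

- Overall: starting material -> target, with free catalyst as catalyst.
- Constant volume, constant temperature.
- Readings of a species count what is bound in complexes too.
- An order is taken over about fifteen percent of the charge, up and down.

I compared the runs at equal times, with 10.0 mM of free catalyst charged in each, so that a loss of catalyst with time, if equal in both, cancels. My measure was the first-order clock, the logarithm of the charge over what remains of it, taking c(target) as the amount turned. For a rate k(t)·c^n with n near one, this clock grows nearly as the charge to the power n less one.

At 48 min the red run stood at 65.5% and the ochre run at 67.6%, so their clocks read 1.07 and 1.13. The ochre clock runs ahead of the red one by a factor 1.06 for a charge factor 1.50, which gave n = 1.14. Carrying the ochre clock to twice its charge put amber at 71.0%.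

The weak link was n itself. A scatter of 1 mM in one red reading shifts it by 0.0336, against an excess over one of 0.140. So I summed the clocks, first over the opening 4 readings of each run, which gave 1.94 for red and 2.06 for ochre, and then over all 8, which gave 5.72 for red and 6.02 for ochre. The charge exponent, the apparent reaction order read from the ratio of those full sums, came to 1.13. With it, the ochre clock gave amber 70.8%, the number I would commit to.

The forecast put the order at 1.12 (0.97 to 1.3) and amber at 70.5% (65% to 77%), on the ground that the first-order plot “runs about 6% higher in ochre throughout”. My share lies slightly higher than the forecast's.

Amber gave 70.7%, and the order near the red charge came out at 1.1.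

    free catalyst + starting material ⇌ catalyst-substrate complex, settled at all times (0.6490 M⁻¹)
    catalyst-substrate complex + starting material ⇌ doubly bound catalyst, settled at all times (45.60 M⁻¹)
    doubly bound catalyst → target + catalyst-substrate complex (11.16 min⁻¹)
    2 free catalyst → 2 spent catalyst (3.324 M⁻¹ min⁻¹)
    2 starting material ⇌ idle substrate dimer, settled at all times (21.90 M⁻¹)

Where 2% of the red charge had turned, the red run made target at 9.0 mM min⁻¹ and the ochre run at 14 mM min⁻¹. Raised by the charge factor to the power 1.13, the red rate becomes 14.2 mM min⁻¹.

The data were computed from invented constants; the scatter is artificial.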